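**Retrosynthetic overview**
- Numbering: the tetrahydrofuran is O1, C2 (ring A, 4-hydroxy-3-methoxyphenyl), C3 and C4 (methyls), C5 (ring B). The side chain is C8' (aryloxy carbon on the ring B oxygen) and C7' (carbinol bearing ring C). The core is 2,3-cis, 3,4-cis, 4,5-trans.
- The plan rests on C2. It holds ring A on the same face as the C3 methyl, which is the crowded and less stable arrangement. It is also bonded to O1, so it can be generated as a ring A-stabilised oxocarbenium carbon and receive its hydrogen last, from the face away from the methyls.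
- Disconnections: both benzyl ethers; the C7'–H bond; the ring C–C7' bond; the ring B O–C8' bond (inversion of ethyl (S)-lactate). Then O1–C2 and C2–H (γ-hydroxy ketone), ring A–C2 (aryllithium plus 3,4-cis-4,5-trans lactone), and C5–H and ring B–C5 (meso anhydride).
- Ring order: rings A, B and C are bought. The anhydride and lactone rings are temporary. The tetrahydrofuran, the only ring built for the target, closes in step 7.

Key step: step 7

Assumption: step 3 is written for the enantiomer of the TADDOL-derived phosphoramidite that steers the aryl group to the carbonyl that gives the (2R,3S)-keto acid. Both enantiomers of the ligand are equally available.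

**Step 1**
Reactants: 1 meso-2,3-dimethylsuccinic acid
Product: 2 cis-2,3-dimethylsuccinic anhydride (meso)
Conditions: AcCl (neat), reflux
Reagents that add atoms: none
Why: Cyclodehydration of a 1,4-diacid through its mixed anhydride with acetyl chloride closes the five-membered anhydride under mild, base-free heating, so the two methine carbons keep their meso (cis) relationship.

**Step 2**
Reactants: 3 4-bromo-2-methoxyphenol
Product: 4 (4-bromo-2-methoxyphenoxy)triisopropylsilane
Conditions: TIPSCl, imidazole, DMF, rt
Reagents that add atoms: triisopropylsilyl chloride, CC(C)[Si](Cl)(C(C)C)C(C)C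
Why: Imidazole-promoted silylation of a phenol gives a bulky aryl silyl ether that tolerates organolithium, organozinc, borohydride and cold BF3 conditions and can later be removed by fluoride beside a benzyl ether.

**Step 3**
Reactants: 4 (4-bromo-2-methoxyphenoxy)triisopropylsilane; 2 cis-2,3-dimethylsuccinic anhydride
Product: 7 (2R,3S)-4-[3-methoxy-4-(triisopropylsilyloxy)phenyl]-2,3-dimethyl-4-oxobutanoic acid, via aryllithium 5 (not isolated), via arylzinc triflate 6 (not isolated)
Conditions: 4, n-BuLi, THF, −78 °C; Zn(OTf)2, −78 °C to rt; then 2, [Rh(cod)Cl]2 (4 mol %), TADDOL-PNMe2 (8 mol %, enantiomer chosen for the (2R,3S)-keto acid), THF, 50 °C; 1 M HCl work-up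
Reagents that add atoms: none
Why: This is the rhodium-catalysed enantioselective desymmetrisation (acyl cross-coupling) of a meso succinic anhydride with an arylzinc reagent made in situ, established for this very anhydride: phosphoramidite-bound monovalent rhodium inserts into one of the two enantiotopic acyl–oxygen bonds, transmetalation from 6 and reductive elimination give the aryl ketone, and since neither methine is touched the cis-dimethyl relationship carries over while the choice of carbonyl fixes C3 as R and C4 as S.

**Step 4**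
Reactants: 7 (2R,3S)-keto acid
Product: 9 (3R,4S,5S)-5-[3-methoxy-4-(triisopropylsilyloxy)phenyl]-3,4-dimethyloxolan-2-one (3,4-cis-4,5-trans lactone), via hydroxy acid 8 (not isolated)
Conditions: LiBH(s-Bu)3 (L-Selectride, 2.5 equiv), THF, −78 to −40 °C; then 1 M HCl, rt
Reagents that add atoms: none
Why: In this Felkin–Anh-controlled ketone reduction followed by acid lactonisation with retention, the branched CH(CH3)CO2Li group stands perpendicular to the carbonyl, so the bulky borohydride enters past the small hydrogen and should give the 4,5-anti (5S) carbinol, which closes on acidification through its own oxygen to the 4,5-trans lactone, any all-cis lactone being removable by chromatography.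

**Step 5**
Reactants: 3 4-bromo-2-methoxyphenol
Product: 10 1-(benzyloxy)-4-bromo-2-methoxybenzene
Conditions: BnBr, K2CO3, DMF, rt
Reagents that add atoms: benzyl bromide, BrCc1ccccc1
Why: Williamson ether synthesis on the phenoxide gives one bromide that serves as the source of both ring A and ring C, with a protecting group orthogonal to the silyl ether of ring B.

**Step 6**
Reactants: 10 1-(benzyloxy)-4-bromo-2-methoxybenzene; 9 3,4-cis-4,5-trans lactone
Product: 12 (2R,3S,4S)-1-[4-(benzyloxy)-3-methoxyphenyl]-4-hydroxy-4-[3-methoxy-4-(triisopropylsilyloxy)phenyl]-2,3-dimethylbutan-1-one (handled crude in equilibrium with its hemiketal), via aryllithium 11 (not isolated)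
Conditions: 10, n-BuLi, THF, −78 °C; then 9, THF, −78 °C; AcOH in THF, −78 °C
Reagents that add atoms: none
Why: Bromine–lithium exchange is followed by single 1,2-addition of the aryllithium to the γ-lactone; the tetrahedral lithium alkoxide persists at −78 °C and blocks a second addition, and the cold acidic quench avoids enolisation of the new ketone, so C3, C4 and C5 are carried over unchanged.

**Step 7**
Reactants: 12 γ-hydroxy ketone (ring A ketone, ring B carbinol)
Product: 15 (2S,3R,4S,5S)-2-[4-(benzyloxy)-3-methoxyphenyl]-5-[3-methoxy-4-(triisopropylsilyloxy)phenyl]-3,4-dimethyloxolane, via cyclic hemiketal 13 (not isolated), via oxocarbenium ion 14 (not isolated)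
Conditions: Et3SiH (5 equiv), BF3·OEt2 (2 equiv), CH2Cl2, −78 °C; Et3N then aq NaHCO3 at −78 °C
Reagents that add atoms: none
Why: The C5 hydroxyl of 12 adds to the ring A ketone in a 5-exo-trig closure to give hemiketal 13, BF3 removes the anomeric hydroxyl as hydroxytrifluoroborate, and cation 14, stabilised by O1 and by the para-benzyloxy group of ring A, forms already at −78 °C. The closest known reaction type is the ionic hydrogenation (silane plus Lewis acid) of 2-aryl cyclic hemiketals made from an aryllithium and a γ-lactone, which is established for 2,5-diaryl-3,4-dimethyltetrahydrofurans and gives the 2,3-cis isomers. In 14 ring A is coplanar with the C2=O1 bond, so a pseudoequatorial C3 methyl would collide with an ortho hydrogen; the envelope with C4 as the flap that turns the C3 methyl pseudoaxial also leaves the C4 methyl and ring B pseudoequatorial and should therefore dominate. Et3SiH attacks C2 of this envelope from its inside face, which is the face opposite both methyl groups, so the new C2–H bond lies anti to the C3 methyl and ring A is pushed cis to it, giving (2S). The selectivity needed is facial selectivity at C2, secured by the adjacent C3 methyl with the C4 methyl on the same face, whereas ring B at C5 sits across O1 and away from the trajectory; C5 keeps its oxygen and its configuration. Because 15 is the kinetic and less stable isomer, the mixture is quenched with Et3N at −78 °C before BF3 can reopen a benzylic C–O bond and let C2 or C5 equilibrate.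

**Step 8**
Reactants: 15 tetrahydrofuran core (ring A benzyl ether, ring B silyl ether)
Product: 16 (2S,3R,4S,5S)-2-[4-(benzyloxy)-3-methoxyphenyl]-5-(4-hydroxy-3-methoxyphenyl)-3,4-dimethyloxolane
Conditions: Bu4NF, AcOH, THF, 0 °C
Reagents that add atoms: none
Why: Fluoride-induced cleavage of the aryl silyl ether, buffered with acetic acid, frees only the ring B phenol and leaves the benzyl ether and the benzylic C–O bonds of the ring untouched.

**Step 9**
Reactants: 16 ring B phenol; 17 ethyl (S)-lactate
Product: 18 ethyl (2R)-2-{4-[(2S,3S,4R,5S)-5-(4-benzyloxy-3-methoxyphenyl)-3,4-dimethyloxolan-2-yl]-2-methoxyphenoxy}propanoate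
Conditions: PPh3, DIAD, THF, 0 °C to rt
Reagents that add atoms: none
Why: Mitsunobu etherification displaces the activated lactate hydroxyl by the phenol in an SN2 step with clean inversion, which sets C8' as R; because 17 is enantiopure, any core of the minor enantiomeric series left from step 3 becomes a diastereomer here and can be removed.

**Step 10**
Reactants: 18 ethyl (R)-2-aryloxypropanoate
Product: 19 (2R)-2-{4-[(2S,3S,4R,5S)-5-(4-benzyloxy-3-methoxyphenyl)-3,4-dimethyloxolan-2-yl]-2-methoxyphenoxy}-N-methoxy-N-methylpropanamide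
Conditions: MeNH(OMe)·HCl, i-PrMgCl, THF, −20 °C; aq NH4Cl
Reagents that add atoms: N,O-dimethylhydroxylamine hydrochloride, CNOC.Cl
Why: In this Weinreb amide formation the chloromagnesium amide aminolyses the ester directly at low temperature, conditions routinely used on lactate-type α-oxygenated esters without loss of configuration at the α carbon.

**Step 11**
Reactants: 10 1-(benzyloxy)-4-bromo-2-methoxybenzene; 19 Weinreb amide
Product: 21 (2R)-1-(4-benzyloxy-3-methoxyphenyl)-2-{4-[(2S,3S,4R,5S)-5-(4-benzyloxy-3-methoxyphenyl)-3,4-dimethyloxolan-2-yl]-2-methoxyphenoxy}propan-1-one, via aryl Grignard reagent 20 (not isolated)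
Conditions: 10, Mg, THF, rt to 40 °C; then 19, THF, 0 °C; aq NH4Cl
Reagents that add atoms: none
Why: In this Weinreb ketone synthesis the Grignard adduct is held as a five-membered magnesium chelate that cannot collapse before the quench, so addition stops at the ketone and the acidic C8'–H of the product never meets the basic reagent.

**Step 12**
Reactants: 21 α-aryloxy aryl ketone
Product: 22 (1S,2R)-1-(4-benzyloxy-3-methoxyphenyl)-2-{4-[(2S,3S,4R,5S)-5-(4-benzyloxy-3-methoxyphenyl)-3,4-dimethyloxolan-2-yl]-2-methoxyphenoxy}propan-1-ol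
Conditions: Zn(BH4)2, Et2O–CH2Cl2, −40 to 0 °C; aq NH4Cl
Reagents that add atoms: none
Why: In this Cram-chelate-controlled ketone reduction divalent zinc ties the carbonyl oxygen to the C8' aryloxy oxygen (assisted by the neighbouring ring B methoxy group) in a five-membered chelate, so borohydride attacks the face that carries the C8' hydrogen instead of the methyl group and should give the erythro (7'S,8'R) alcohol.

**Step 13**
Reactants: 22 bis(benzyl ether) of the target
Product: 23 target CNP0171079.3
Conditions: H2 (1 atm), 10% Pd/C, EtOAc, rt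
Reagents that add atoms: none
Why: Catalytic hydrogenolysis cleaves the two aryl benzyl ethers much faster than the secondary benzylic C–O bonds of the tetrahydrofuran and of C7' in a neutral aprotic solvent, so stopping after uptake of two equivalents of hydrogen should release both phenols with all six stereocentres intact.

**Compound list**
1 | meso-2,3-dimethylsuccinic acid | OC(=O)[C@H](C)[C@H](C)C(=O)O | starting material
2 | cis-2,3-dimethylsuccinic anhydride (meso) | O=C1OC(=O)[C@@H](C)[C@H]1C | intermediate
3 | 4-bromo-2-methoxyphenol | COc1cc(Br)ccc1O | starting material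
4 | (4-bromo-2-methoxyphenoxy)triisopropylsilane | COc1cc(Br)ccc1O[Si](C(C)C)(C(C)C)C(C)C | intermediate
5 | [3-methoxy-4-(triisopropylsilyloxy)phenyl]lithium | COc1cc([Li])ccc1O[Si](C(C)C)(C(C)C)C(C)C | intermediate
6 | [3-methoxy-4-(triisopropylsilyloxy)phenyl]zinc triflate | COc1cc([Zn]OS(=O)(=O)C(F)(F)F)ccc1O[Si](C(C)C)(C(C)C)C(C)C | intermediate
7 | (2R,3S)-4-[3-methoxy-4-(triisopropylsilyloxy)phenyl]-2,3-dimethyl-4-oxobutanoic acid | OC(=O)[C@H](C)[C@H](C)C(=O)c1ccc(O[Si](C(C)C)(C(C)C)C(C)C)c(OC)c1 | intermediate
8 | (2R,3S,4S)-4-hydroxy-4-[3-methoxy-4-(triisopropylsilyloxy)phenyl]-2,3-dimethylbutanoic acid | OC(=O)[C@H](C)[C@H](C)[C@H](O)c1ccc(O[Si](C(C)C)(C(C)C)C(C)C)c(OC)c1 | intermediate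
9 | (3R,4S,5S)-5-[3-methoxy-4-(triisopropylsilyloxy)phenyl]-3,4-dimethyloxolan-2-one | O=C1O[C@H](c2ccc(O[Si](C(C)C)(C(C)C)C(C)C)c(OC)c2)[C@@H](C)[C@H]1C | intermediate
10 | 1-(benzyloxy)-4-bromo-2-methoxybenzene | COc1cc(Br)ccc1OCc1ccccc1 | intermediate
11 | [4-(benzyloxy)-3-methoxyphenyl]lithium | COc1cc([Li])ccc1OCc1ccccc1 | intermediate
12 | (2R,3S,4S)-1-[4-(benzyloxy)-3-methoxyphenyl]-4-hydroxy-4-[3-methoxy-4-(triisopropylsilyloxy)phenyl]-2,3-dimethylbutan-1-one | COc1cc(C(=O)[C@H](C)[C@H](C)[C@H](O)c2ccc(O[Si](C(C)C)(C(C)C)C(C)C)c(OC)c2)ccc1OCc1ccccc1 | intermediate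
13 | (3R,4S,5S)-2-[4-(benzyloxy)-3-methoxyphenyl]-5-[3-methoxy-4-(triisopropylsilyloxy)phenyl]-3,4-dimethyloxolan-2-ol (both C2 anomers) | COc1cc(C2(O)O[C@H](c3ccc(O[Si](C(C)C)(C(C)C)C(C)C)c(OC)c3)[C@@H](C)[C@H]2C)ccc1OCc1ccccc1 | intermediate
14 | 2-aryl oxocarbenium ion (C2=O1 cation; C3, C4 and C5 as in 13) as its hydroxytrifluoroborate | COc1cc(C2=[O+][C@H](c3ccc(O[Si](C(C)C)(C(C)C)C(C)C)c(OC)c3)[C@@H](C)[C@H]2C)ccc1OCc1ccccc1.O[B-](F)(F)F | intermediate
15 | (2S,3R,4S,5S)-2-[4-(benzyloxy)-3-methoxyphenyl]-5-[3-methoxy-4-(triisopropylsilyloxy)phenyl]-3,4-dimethyloxolane | COc1cc([C@H]2O[C@H](c3ccc(O[Si](C(C)C)(C(C)C)C(C)C)c(OC)c3)[C@@H](C)[C@H]2C)ccc1OCc1ccccc1 | intermediate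
16 | (2S,3R,4S,5S)-2-[4-(benzyloxy)-3-methoxyphenyl]-5-(4-hydroxy-3-methoxyphenyl)-3,4-dimethyloxolane | COc1cc([C@H]2O[C@H](c3ccc(O)c(OC)c3)[C@@H](C)[C@H]2C)ccc1OCc1ccccc1 | intermediate
17 | ethyl (S)-lactate | C[C@H](O)C(=O)OCC | starting material
18 | ethyl (2R)-2-{4-[(2S,3S,4R,5S)-5-(4-benzyloxy-3-methoxyphenyl)-3,4-dimethyloxolan-2-yl]-2-methoxyphenoxy}propanoate | COc1cc([C@H]2O[C@H](c3ccc(O[C@H](C)C(=O)OCC)c(OC)c3)[C@@H](C)[C@H]2C)ccc1OCc1ccccc1 | intermediate
19 | (2R)-2-{4-[(2S,3S,4R,5S)-5-(4-benzyloxy-3-methoxyphenyl)-3,4-dimethyloxolan-2-yl]-2-methoxyphenoxy}-N-methoxy-N-methylpropanamide | COc1cc([C@H]2O[C@H](c3ccc(O[C@H](C)C(=O)N(C)OC)c(OC)c3)[C@@H](C)[C@H]2C)ccc1OCc1ccccc1 | intermediate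
20 | [4-(benzyloxy)-3-methoxyphenyl]magnesium bromide | COc1cc([Mg]Br)ccc1OCc1ccccc1 | intermediate
21 | (2R)-1-(4-benzyloxy-3-methoxyphenyl)-2-{4-[(2S,3S,4R,5S)-5-(4-benzyloxy-3-methoxyphenyl)-3,4-dimethyloxolan-2-yl]-2-methoxyphenoxy}propan-1-one | COc1cc([C@H]2O[C@H](c3ccc(O[C@H](C)C(=O)c4ccc(OCc5ccccc5)c(OC)c4)c(OC)c3)[C@@H](C)[C@H]2C)ccc1OCc1ccccc1 | intermediate
22 | (1S,2R)-1-(4-benzyloxy-3-methoxyphenyl)-2-{4-[(2S,3S,4R,5S)-5-(4-benzyloxy-3-methoxyphenyl)-3,4-dimethyloxolan-2-yl]-2-methoxyphenoxy}propan-1-ol | COc1cc([C@H]2O[C@H](c3ccc(O[C@H](C)[C@@H](O)c4ccc(OCc5ccccc5)c(OC)c4)c(OC)c3)[C@@H](C)[C@H]2C)ccc1OCc1ccccc1 | intermediate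
23 | 4-[(1S,2R)-1-hydroxy-2-{4-[(2S,3S,4R,5S)-5-(4-hydroxy-3-methoxyphenyl)-3,4-dimethyloxolan-2-yl]-2-methoxyphenoxy}propyl]-2-methoxyphenol (CNP0171079.3) | COc1cc([C@H]2O[C@H](c3ccc(O[C@H](C)[C@@H](O)c4ccc(O)c(OC)c4)c(OC)c3)[C@@H](C)[C@H]2C)ccc1O | target

**Total step count:** 13
**Longest linear sequence:** 11 steps (step 2 or 1, then 3, 4 and 6 to 13)

**Steps most likely to fail**

**Step 7.**
- Risk: the hydride transfer may lose its facial bias. Alternatively, the Lewis acid may reopen a benzylic C–O bond after the reduction, which would let C2 drift to the more stable 2,3-trans arrangement.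
- Fallback idea: C2 is set on the open chain by reagent control. The ring is then closed at its other end (O1–C5) through a para-quinone methide that only the silylated ring B can form.
- Route: it sets out from 12. Ac2O, pyridine and catalytic DMAP trap the open-chain form as the C5 keto acetate F1.
- Corey–Bakshi–Shibata reduction with (R)-Me-CBS and BH3·SMe2 follows. Ring A acts as the large group and the reagent has to override the Felkin–Anh preference. This gives the (2S)-hydroxy acetate F2.
- Bu4NF then removes the silyl group, and the phenoxide expels acetate by 1,6-elimination to give the ring B para-quinone methide F3.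
- The C2 hydroxyl adds to the methide carbon in a reversible 5-exo-trig oxa-1,6-addition. This places ring B trans to the C4 methyl, because the all-cis alternative is far more crowded. C2 is never activated and keeps its configuration.
- Return: the product is phenol 16, where the route is rejoined, and step 8 is no longer needed.

**Step 4.**
- Risk: the Felkin–Anh bias may be too weak, for instance if the carboxylate takes part in hydride delivery. Much syn carbinol, and hence all-cis lactone, would then form.
- Fallback idea: kinetic diastereoselection is replaced by thermodynamic control at C5.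
- Route: it sets out from 7. Unselective reduction with NaBH4 in MeOH and an acidic work-up give 9 together with the all-cis lactone F4.
- The mixture is stirred with CF3CO2H in CH2Cl2, which reversibly ionises the C5–O bond to the para-silyloxybenzyl cation. Reclosure funnels the material into the less crowded 4,5-trans lactone. C3 and C4 are not enolised under these acidic conditions.
- Return: the route is rejoined at 9.

**Step 12.**
- Risk: the weakly basic aryl ether oxygen may chelate poorly, so open Felkin–Anh transition states would compete and the erythro selectivity would erode.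
- Fallback idea: C7' is set by carbon–carbon bond formation instead of hydride delivery. In that mode the non-chelated polar Felkin–Anh pathway is the one that leads to the erythro isomer.
- Route: it sets out from 18. i-Bu2AlH in toluene at −78 °C gives the (R)-2-aryloxypropanal F5, which is used at once to protect C8'.
- Aryllithium 11 is transmetalated with ClTi(OiPr)3 to the non-chelating aryltitanium triisopropoxide F6. This adds to F5 anti to the aryloxy group.
- Return: the adduct is 22, where the route is rejoined, and steps 10 and 11 are bypassed.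

**Further compounds**
F1 | step 7 | (1S,2S,3R)-4-(4-benzyloxy-3-methoxyphenyl)-1-[3-methoxy-4-(triisopropylsilyloxy)phenyl]-2,3-dimethyl-4-oxobutyl acetate | COc1cc(C(=O)[C@H](C)[C@H](C)[C@H](OC(C)=O)c2ccc(O[Si](C(C)C)(C(C)C)C(C)C)c(OC)c2)ccc1OCc1ccccc1
F2 | step 7 | (1S,2S,3R,4S)-4-(4-benzyloxy-3-methoxyphenyl)-4-hydroxy-1-[3-methoxy-4-(triisopropylsilyloxy)phenyl]-2,3-dimethylbutyl acetate | COc1cc([C@@H](O)[C@H](C)[C@H](C)[C@H](OC(C)=O)c2ccc(O[Si](C(C)C)(C(C)C)C(C)C)c(OC)c2)ccc1OCc1ccccc1
F3 | step 7 | ring B para-quinone methide (C5 as exocyclic methide carbon; C2, C3 and C4 as in F2) | COc1cc([C@@H](O)[C@H](C)[C@H](C)C=C2C=CC(=O)C(OC)=C2)ccc1OCc1ccccc1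
F4 | step 4 | (3R,4S,5R)-5-[3-methoxy-4-(triisopropylsilyloxy)phenyl]-3,4-dimethyloxolan-2-one (all-cis lactone) | O=C1O[C@@H](c2ccc(O[Si](C(C)C)(C(C)C)C(C)C)c(OC)c2)[C@@H](C)[C@H]1C
F5 | step 12 | (2R)-2-{4-[(2S,3S,4R,5S)-5-(4-benzyloxy-3-methoxyphenyl)-3,4-dimethyloxolan-2-yl]-2-methoxyphenoxy}propanal | COc1cc([C@H]2O[C@H](c3ccc(O[C@H](C)C=O)c(OC)c3)[C@@H](C)[C@H]2C)ccc1OCc1ccccc1
F6 | step 12 | [4-(benzyloxy)-3-methoxyphenyl]titanium triisopropoxide | COc1cc([Ti](OC(C)C)(OC(C)C)OC(C)C)ccc1OCc1ccccc1
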